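**Retrosynthetic overview**
1. The C3–Br bond comes from SN2 bromination (inversion) of the axial secondary alcohol of a cis-1,3-diol, itself from hydride reduction of a tertiary β-hydroxy ketone.
2. Key disconnection: the C1–O bond of the tertiary carbinol, made by catalyst-controlled oxygenation (net conjugate hydration) of the ring A enone.
3. The ring A enone comes from a dimedone-type vinylogous ester by MeLi addition and carbonyl transposition; the bromomethylidene comes from the ring B enone by Wittig reaction.
4. The spiro stereocentre comes from desymmetrising enolisation and dehydrogenation of an achiral spiro dione.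
5. Ring order: ring A is bought (dimedone ethyl enol ether); ring B is built on it by Diels–Alder reaction of the derived exo-methylene enone with 2-(trimethylsilyloxy)butadiene.

Assumption: the sense of induction of the chiral lithium amide (step 3) and of the cinchona amine (step 6) is taken from the closest simple models; both exist in both enantiomeric or pseudo-enantiomeric forms, and the form giving the configuration drawn is used.

**Route**

Step 1
Reactants: 1 3-ethoxy-5,5-dimethylcyclohex-2-en-1-one; 2 dimethylmethylideneammonium iodide (Eschenmoser's salt)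
Product: 5 3-ethoxy-5,5-dimethyl-6-methylidenecyclohex-2-en-1-one, via Mannich base 3 (not isolated), via methiodide 4 (not isolated)
Conditions: LiN(i-Pr)2, THF, −78 °C; 2, −78 °C to rt; MeI, rt; aq. NaHCO3, CH2Cl2, rt
Reagents that add atoms: none
Why: Eschenmoser methylenation: the kinetic enolate can only form at the α′ CH2 between the carbonyl and the gem-dimethyl carbon, and Mannich reaction, N-methylation and mild-base loss of trimethylamine give the exo-methylene enone without creating a stereocentre.

Step 2
Reactants: 5 3-ethoxy-5,5-dimethyl-6-methylidenecyclohex-2-en-1-one; 6 2-(trimethylsilyloxy)buta-1,3-diene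
Product: 8 3-ethoxy-5,5-dimethylspiro[5.5]undec-2-ene-1,9-dione, via cycloadduct 7 (not isolated)
Conditions: toluene, BHT (cat.), 140 °C, sealed tube; then K2CO3 (cat.), EtOH, 0 °C
Reagents that add atoms: none
Why: Thermal Diels–Alder reaction of the exo-methylene enone (a 3,3-dimethyl-2-methylenecyclohexanone-type dienophile) with the 2-silyloxydiene builds ring B and the quaternary spiro carbon with para regiochemistry, and catalytic ethanolysis of the silyl enol ether leaves the vinylogous ester intact; ring B of 8 is symmetric, so there is no stereocentre yet.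

Step 3
Reactants: 8 3-ethoxy-5,5-dimethylspiro[5.5]undec-2-ene-1,9-dione
Product: 10 (6S)-3-ethoxy-5,5-dimethylspiro[5.5]undeca-2,7-diene-1,9-dione, via silyl enol ether 9 (not isolated)
Conditions: (S,S)-bis(1-phenylethyl)amine·HCl, n-BuLi (2 equiv), THF, −78 °C; Me3SiCl, 8, −100 °C; then Pd(OAc)2 (1.1 equiv), MeCN, rt
Reagents that add atoms: none
Why: Enantioselective deprotonation with a chiral lithium amide under in-situ Me3SiCl quench (Simpkins–Koga desymmetrisation) removes one of the two enantiotopic axial α-protons of the ring B ketone, which is locked with the ring A carbonyl carbon axial and the CMe2 carbon equatorial, and Saegusa–Ito oxidation of that enol ether places the double bond at C7=C8 and so fixes the spiro carbon as 6S.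

Step 4
Reactants: 10 (6S)-3-ethoxy-5,5-dimethylspiro[5.5]undeca-2,7-diene-1,9-dione; 11 (bromomethyl)triphenylphosphonium bromide
Product: 12 (6S,9E)-9-(bromomethylidene)-3-ethoxy-5,5-dimethylspiro[5.5]undeca-2,7-dien-1-one
Conditions: 11, KOt-Bu, THF, −78 °C; then 10, −78 °C to rt; chromatography
Reagents that add atoms: none
Why: Wittig bromomethylenation of the ring B enone carbonyl (the vinylogous ester carbonyl is inert to the ylide), in which bromine is expected to end up mainly syn to the bulkier sp3 carbon C10 (9E); the minor 9Z isomer is removed by chromatography and C6 is untouched.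

Step 5
Reactants: 12 (6S,9E)-9-(bromomethylidene)-3-ethoxy-5,5-dimethylspiro[5.5]undeca-2,7-dien-1-one
Product: 14 (6S,9E)-9-(bromomethylidene)-1,5,5-trimethylspiro[5.5]undeca-1,7-dien-3-one, via tertiary carbinol 13 (not isolated)
Conditions: MeLi, CeCl3, THF, −78 to 0 °C; then 1 M aq. HCl, rt
Reagents that add atoms: methyllithium, [Li]C; water, O
Why: Stork–Danheiser transposition: the non-basic organocerium reagent adds 1,2 to the hindered vinylogous ester carbonyl without touching the vinyl bromide, and acid-induced loss of water followed by hydrolysis of the alkoxy-allyl cation moves the carbonyl to C3 and leaves the methyl group on C1.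

Step 6
Reactants: 14 (6S,9E)-9-(bromomethylidene)-1,5,5-trimethylspiro[5.5]undeca-1,7-dien-3-one
Product: 16 (1S,6S,9E)-9-(bromomethylidene)-1-hydroxy-1,5,5-trimethylspiro[5.5]undec-7-en-3-one, via epoxy ketone 15 (not isolated)
Conditions: 9-amino-9-deoxy-epi-quinidine (10 mol%), CF3CO2H (20 mol%), 50% aq. H2O2, dioxane, 40 °C; aq. Na2S2O3/citrate wash; then SmI2 (2.2 equiv), THF–MeOH, −90 °C
Reagents that add atoms: hydrogen peroxide, OO
Why: Proposed new method: a catalyst-controlled net conjugate hydration of a β-methyl enone whose β-carbon is flanked by the spiro quaternary carbon, in which the primary amine condenses with the unhindered C3 ketone to an iminium ion, the protonated quinuclidine delivers hydroperoxide to C1 on the ring A face that carries C11 (forming the C1–O bond), the β-peroxy enamine closes to the 1R,2R epoxide, and after the amine is washed out SmI2 cleaves only the Cα–O bond through the ketyl and samarium enolate to leave the 1S tertiary carbinol at a temperature where β-elimination and retro-aldol do not occur; the closest known reactions are the amine-salt-catalysed asymmetric Weitz–Scheffer epoxidation of simple cyclic enones and the SmI2 opening of α,β-epoxy ketones, neither shown at a β-carbon next to a fully substituted spiro centre or used to override a neighbouring stereogenic spiro carbon.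

Step 7
Reactants: 16 (1S,6S,9E)-9-(bromomethylidene)-1-hydroxy-1,5,5-trimethylspiro[5.5]undec-7-en-3-one
Product: 17 (1S,3S,6S,9E)-9-(bromomethylidene)-1,5,5-trimethylspiro[5.5]undec-7-ene-1,3-diol
Conditions: LiBH(s-Bu)3, THF, −78 °C; then H2O
Reagents that add atoms: none
Why: Bulky-borohydride ketone reduction: in the preferred chair the axial face of the C3 carbonyl is blocked by the syn-axial C1 hydroxyl and C5 methyl, so hydride enters equatorially and gives the axial 3S alcohol cis to the C1 hydroxyl.

Step 8
Reactants: 17 (1S,3S,6S,9E)-9-(bromomethylidene)-1,5,5-trimethylspiro[5.5]undec-7-ene-1,3-diol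
Product: 18 (1S,3R,6S,9E)-3-bromo-9-(bromomethylidene)-1,5,5-trimethylspiro[5.5]undec-7-en-1-ol
Conditions: CBr4, PPh3, CH2Cl2, 0 °C to rt
Reagents that add atoms: carbon tetrabromide, BrC(Br)(Br)Br
Why: Appel reaction: the axial secondary oxyphosphonium is displaced by bromide in an SN2 step with inversion (3S to 3R, bromine equatorial and trans to the C1 hydroxyl), the hindered tertiary alcohol does not react, and the cis arrangement rules out oxetane formation and Grob fragmentation.

**Compound list**

1 | 3-ethoxy-5,5-dimethylcyclohex-2-en-1-one | CCOC1=CC(=O)CC(C)(C)C1 | starting material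
2 | dimethylmethylideneammonium iodide (Eschenmoser's salt) | C=[N+](C)C.[I-] | starting material
3 | 6-[(dimethylamino)methyl]-3-ethoxy-5,5-dimethylcyclohex-2-en-1-one (racemic Mannich base) | CCOC1=CC(=O)C(CN(C)C)C(C)(C)C1 | intermediate
4 | [(4-ethoxy-6,6-dimethyl-2-oxocyclohex-3-en-1-yl)methyl]trimethylammonium iodide (racemic methiodide) | CCOC1=CC(=O)C(C[N+](C)(C)C)C(C)(C)C1.[I-] | intermediate
5 | 3-ethoxy-5,5-dimethyl-6-methylidenecyclohex-2-en-1-one | CCOC1=CC(=O)C(=C)C(C)(C)C1 | intermediate
6 | 2-(trimethylsilyloxy)buta-1,3-diene | C=CC(=C)O[Si](C)(C)C | starting material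
7 | 3-ethoxy-5,5-dimethyl-9-(trimethylsilyloxy)spiro[5.5]undeca-2,8-dien-1-one (racemic cycloadduct) | CCOC1=CC(=O)C2(CC=C(O[Si](C)(C)C)CC2)C(C)(C)C1 | intermediate
8 | 3-ethoxy-5,5-dimethylspiro[5.5]undec-2-ene-1,9-dione (achiral) | CCOC1=CC(=O)C2(CCC(=O)CC2)C(C)(C)C1 | intermediate
9 | (6S)-3-ethoxy-5,5-dimethyl-9-(trimethylsilyloxy)spiro[5.5]undeca-2,8-dien-1-one | CC1(C)CC(OCC)=CC(=O)[C@@]12CC=C(O[Si](C)(C)C)CC2 | intermediate
10 | (6S)-3-ethoxy-5,5-dimethylspiro[5.5]undeca-2,7-diene-1,9-dione | CC1(C)CC(OCC)=CC(=O)[C@@]12C=CC(=O)CC2 | intermediate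
11 | (bromomethyl)triphenylphosphonium bromide | BrC[P+](c1ccccc1)(c1ccccc1)c1ccccc1.[Br-] | starting material
12 | (6S,9E)-9-(bromomethylidene)-3-ethoxy-5,5-dimethylspiro[5.5]undeca-2,7-dien-1-one | CC1(C)CC(OCC)=CC(=O)[C@@]12C=C/C(=C/Br)CC2 | intermediate
13 | (6S,9E)-9-(bromomethylidene)-3-ethoxy-1,5,5-trimethylspiro[5.5]undeca-2,7-dien-1-ol (both C1 epimers) | CC1(C)CC(OCC)=CC(C)(O)[C@@]12C=C/C(=C/Br)CC2 | intermediate
14 | (6S,9E)-9-(bromomethylidene)-1,5,5-trimethylspiro[5.5]undeca-1,7-dien-3-one | CC1(C)CC(=O)C=C(C)[C@@]12C=C/C(=C/Br)CC2 | intermediate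
15 | (1R,2R,6S,9E)-9-(bromomethylidene)-1,2-epoxy-1,5,5-trimethylspiro[5.5]undec-7-en-3-one | CC1(C)CC(=O)[C@@H]2O[C@]2(C)[C@@]13C=C/C(=C/Br)CC3 | intermediate
16 | (1S,6S,9E)-9-(bromomethylidene)-1-hydroxy-1,5,5-trimethylspiro[5.5]undec-7-en-3-one | CC1(C)CC(=O)C[C@](C)(O)[C@@]12C=C/C(=C/Br)CC2 | intermediate
17 | (1S,3S,6S,9E)-9-(bromomethylidene)-1,5,5-trimethylspiro[5.5]undec-7-ene-1,3-diol | CC1(C)C[C@H](O)C[C@](C)(O)[C@@]12C=C/C(=C/Br)CC2 | intermediate
18 | (1S,3R,6S,9E)-3-bromo-9-(bromomethylidene)-1,5,5-trimethylspiro[5.5]undec-7-en-1-ol | CC1(C)C[C@@H](Br)C[C@](C)(O)[C@@]12C=C/C(=C/Br)CC2 | target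

**Step count and risks**

Total step count: 8. Longest linear sequence: 8 steps (1 to 18; all other components are purchased).

The three steps most likely to fail:

Step 6 (the proposed new step). Hydroperoxide may not reach the hindered β-carbon, or the amine may not override the substrate's own facial bias; the quinine-derived pseudo-enantiomer is the first variation. The fallback uses only established reactions and sets out from 14. Corey–Bakshi–Shibata reduction (2-methyl-CBS-oxazaborolidine, BH3·SMe2) gives the allylic alcohol (3S,6S,9E)-9-(bromomethylidene)-1,5,5-trimethylspiro[5.5]undeca-1,7-dien-3-ol F3. Its hydroxyl directs VO(acac)2/t-BuOOH epoxidation to the same face, giving the cis epoxy alcohol (1R,2S,3S,6S,9E)-9-(bromomethylidene)-1,2-epoxy-1,5,5-trimethylspiro[5.5]undec-7-en-3-ol F4; the bromodiene is not an allylic alcohol and is left alone. Dess–Martin oxidation of F4 comes back to the route at epoxy ketone 15, which is opened with SmI2 to 16 as in step 6.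

Step 3. The chiral lithium amide has not been used on this spiro dione, and the enantiomeric excess may be moderate. Material of the wrong spiro configuration becomes a separable diastereomer after the catalyst-controlled step 6, which upgrades purity. The fallback sets out from 8. Double dehydrogenation with IBX (3 equiv, DMSO, 80 °C) gives the achiral cross-conjugated dienone 3-ethoxy-5,5-dimethylspiro[5.5]undeca-2,7,10-triene-1,9-dione F1; ring A has no position that can be dehydrogenated. Enantioselective conjugate reduction of one of the two enantiotopic ring B double bonds by an ene-reductase of the old-yellow-enzyme family (NADPH, glucose/glucose dehydrogenase recycling) comes back to the route at 10.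

Step 4. The Wittig reaction may give a poor E/Z ratio or a difficult separation. The fallback sets out from 10. Ramirez olefination (CBr4, PPh3, CH2Cl2) gives (6S)-9-(dibromomethylidene)-3-ethoxy-5,5-dimethylspiro[5.5]undeca-2,7-dien-1-one F2, which has no alkene geometry. Pd(PPh3)4-catalysed hydrogenolysis with Bu3SnH then removes the less hindered bromine, the one syn to the sp2 carbon C8, and comes back to the route at 12 with the bromine syn to C10.

**Further compounds**

F1 | step 3 | 3-ethoxy-5,5-dimethylspiro[5.5]undeca-2,7,10-triene-1,9-dione | CCOC1=CC(=O)C2(C=CC(=O)C=C2)C(C)(C)C1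
F2 | step 4 | (6S)-9-(dibromomethylidene)-3-ethoxy-5,5-dimethylspiro[5.5]undeca-2,7-dien-1-one | CC1(C)CC(OCC)=CC(=O)[C@@]12C=CC(=C(Br)Br)CC2
F3 | step 6 | (3S,6S,9E)-9-(bromomethylidene)-1,5,5-trimethylspiro[5.5]undeca-1,7-dien-3-ol | CC1(C)C[C@H](O)C=C(C)[C@@]12C=C/C(=C/Br)CC2
F4 | step 6 | (1R,2S,3S,6S,9E)-9-(bromomethylidene)-1,2-epoxy-1,5,5-trimethylspiro[5.5]undec-7-en-3-ol | CC1(C)C[C@H](O)[C@@H]2O[C@]2(C)[C@@]13C=C/C(=C/Br)CC3
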